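The plan cuts ring A at C5–C6 and C7–C8. Ring A is a phloroglucinol in which O1 (on C8a), O5 and O7 alternate with C4a, the unsubstituted C6 and the bridge-bearing C8. The four carbons C5, C8, C8a and C4a can therefore be stored as a cyclobutenone on the C4a–C8a edge of a finished, enantiopure ring C. Heating this ketone with a two-carbon silyl ynol ether builds the whole aromatic ring in one operation. It places the ring D benzyl group on C8 automatically and leaves O5 and O7 differentiated. The precursor is a 2-oxabicyclo[4.2.0]oct-1(8)-en-7-one that already carries rings B and D and both stereocentres.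

Key step: step 16

Abbreviations: ArB = 3,4-bis(benzyloxy)phenyl; ArD = 2,6-bis(benzyloxy)-4-methoxy-3-methyl-5-(2-methylpropanoyl)phenyl. Flavan numbering (O1, C2–C4, C4a, C5–C8, C8a) is used for all atoms of rings A and C.

Assumption: the bicyclic intermediates are carried as epimer mixtures at C4a, C8 and C8a, because these centres all end as sp2 carbons of ring A; the SEGPHOS antipode is the one that sends the allyl fragment to the Si face of the aldehyde.

Step 1
Reactants: 1 acrolein; 2 benzoic anhydride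
Product: 3 prop-2-ene-1,1-diyl dibenzoate
Conditions: H2SO4 (cat.), CH2Cl2, 0 °C to rt
Reagents that add atoms: none
Why: Acid-catalysed acylal formation, the 1,1-addition of an anhydride across an aldehyde carbonyl, is the standard way to acrolein gem-diesters and creates no stereocentre.

Step 2
Reactants: 4 3,4-bis(benzyloxy)benzaldehyde; 3 prop-2-ene-1,1-diyl dibenzoate
Product: 5 (1R,2S)-1-ArB-1-hydroxybut-3-en-2-yl benzoate
Conditions: [Ir(cod)Cl]2 (2.5 mol %), SEGPHOS (5 mol %), 4-chloro-3-nitrobenzoic acid (10 mol %), Cs2CO3 (20 mol %), i-PrOH (2 equiv), THF, 80 °C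
Reagents that add atoms: none
Why: Krische allylation in its anti-(acyloxy)allylation form: transfer hydrogenation from 2-propanol turns 3 into an (E)-σ-(benzoyloxy)allyliridium species that adds to 4 through a closed chair transition state, which sets C2 and C3 anti, while the chiral bisphosphine selects the Si face of the aldehyde and so fixes 2R,3S (flavan numbering).

Step 3
Reactants: 5 (1R,2S)-1-ArB-1-hydroxybut-3-en-2-yl benzoate
Product: 7 lactol (2R,3S)-2-ArB-6-hydroxytetrahydropyran-3-yl benzoate (both anomers), via hydroxy aldehyde 6 (not isolated)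
Conditions: Rh(acac)(CO)2 (1 mol %), Xantphos (3 mol %), CO/H2 (1:1, 15 bar), toluene, 70 °C
Reagents that add atoms: carbon monoxide, [C-]#[O+]
Why: Linear-selective rhodium hydroformylation of a homoallylic alcohol: the wide-bite-angle diphosphine puts the formyl carbon (future C8a) on the terminal carbon, the C2 hydroxyl closes the six-membered lactol because O3 is blocked as the benzoate, and the new anomeric centre is left uncontrolled since step 4 removes it.

Step 4
Reactants: 7 lactol (2R,3S)-2-ArB-6-hydroxytetrahydropyran-3-yl benzoate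
Product: 8 (2R,3S)-2-ArB-3,4-dihydro-2H-pyran-3-yl benzoate
Conditions: MsCl, Et3N, CH2Cl2, 0 °C to reflux
Reagents that add atoms: none
Why: Lactol dehydration by mesylation and amine-induced elimination through the oxocarbenium ion is the usual entry to cyclic enol ethers and does not touch C2 or C3.

Step 5
Reactants: 9 2-methylphloroglucinol; 10 isobutyryl chloride
Product: 11 2-methyl-1-(2,4,6-trihydroxy-3-methylphenyl)propan-1-one
Conditions: AlCl3 (3.5 equiv), CH2Cl2–PhNO2, 0 to 40 °C; aqueous HCl work-up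
Reagents that add atoms: none
Why: Friedel–Crafts C-acylation of a phloroglucinol, in which the two free ring positions of 9 are equivalent so that only one ketone can form.

Step 6
Reactants: 11 2-methyl-1-(2,4,6-trihydroxy-3-methylphenyl)propan-1-one
Product: 12 1-[4,6-bis(benzyloxy)-2-hydroxy-3-methylphenyl]-2-methylpropan-1-one
Conditions: BnBr (2.1 equiv), K2CO3, DMF, rt to 40 °C
Reagents that add atoms: benzyl bromide, BrCc1ccccc1
Why: Williamson etherification under weak base takes the para hydroxyl and the less hindered ortho hydroxyl, whereas the hydroxyl wedged between the methyl and the acyl group stays chelated to the ketone and free.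

Step 7
Reactants: 12 1-[4,6-bis(benzyloxy)-2-hydroxy-3-methylphenyl]-2-methylpropan-1-one
Product: 13 1-[4,6-bis(benzyloxy)-2-methoxy-3-methylphenyl]-2-methylpropan-1-one
Conditions: MeI (excess), K2CO3, DMF, 50 °C
Reagents that add atoms: iodomethane, CI
Why: Williamson methylation of the one remaining, chelated phenol is forced by excess small electrophile and puts the methyl ether between the ring methyl and the acyl group as ring D requires.

Step 8
Reactants: 13 1-[4,6-bis(benzyloxy)-2-methoxy-3-methylphenyl]-2-methylpropan-1-one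
Product: 14 1-[4,6-bis(benzyloxy)-5-iodo-2-methoxy-3-methylphenyl]-2-methylpropan-1-one
Conditions: NIS, CF3CO2H (cat.), MeCN, rt
Reagents that add atoms: N-iodosuccinimide, O=C1CCC(=O)N1I
Why: Electrophilic aromatic iodination can only strike the single free position, which is activated by two ortho alkoxy groups and one para alkoxy group.

Step 9
Reactants: 14 1-[4,6-bis(benzyloxy)-5-iodo-2-methoxy-3-methylphenyl]-2-methylpropan-1-one; 15 (3-ethoxy-3-oxopropyl)zinc bromide
Product: 16 ethyl 3-ArD-propanoate
Conditions: Pd(OAc)2 (3 mol %), SPhos (6 mol %), THF, 50 °C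
Reagents that add atoms: none
Why: Negishi sp2–sp3 coupling, in which the zinc homoenolate ignores the hindered ketone and the bulky biarylphosphine lets zerovalent palladium handle the di-ortho-substituted iodide while reductive elimination outruns β-hydride loss.

Step 10
Reactants: 16 ethyl 3-ArD-propanoate
Product: 17 ethyl 2-chloro-3-ArD-propanoate (racemic)
Conditions: LiN(iPr)2 (1.1 equiv), THF, −78 °C; then C2Cl6, −78 to −20 °C
Reagents that add atoms: hexachloroethane, ClC(Cl)(Cl)C(Cl)(Cl)Cl
Why: Kinetic ester enolate chlorination, selective because the aryl isopropyl ketone offers only a tertiary α-hydrogen behind two ortho substituents (any ketone enolate would simply be returned on quenching), and the new racemic centre is erased when the ketene forms.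

Step 11
Reactants: 17 ethyl 2-chloro-3-ArD-propanoate
Product: 18 2-chloro-3-ArD-propanoic acid
Conditions: LiOH, THF–H2O, 0 °C; then 1 M HCl
Reagents that add atoms: lithium hydroxide, [Li+].[OH-]
Why: Cold saponification of an unhindered ethyl ester is faster than substitution or elimination at the α-chloride and leaves ethers and ketone alone.

Step 12
Reactants: 18 2-chloro-3-ArD-propanoic acid; 8 (2R,3S)-2-ArB-3,4-dihydro-2H-pyran-3-yl benzoate
Product: 21 chlorocyclobutanone (3R,4S)-3-ArB-8-chloro-8-(ArD-methyl)-7-oxo-2-oxabicyclo[4.2.0]octan-4-yl benzoate (epimers at C1/C6/C8), via acid chloride 19 (not isolated), via chloroketene 20 (not isolated)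
Conditions: (COCl)2, DMF (cat.), CH2Cl2, 0 °C to rt, evaporate; then 8, Et3N (slow addition), toluene, rt
Reagents that add atoms: none
Why: Thermal [2+2] cycloaddition of an alkyl(chloro)ketene to a cyclic enol ether, a reaction known for dihydropyran itself, in which polarity joins the ketene carbonyl C5 to the nucleophilic C4a and C8 to the oxygen-bearing C8a, and the three new centres form as mixtures that are erased later.

Step 13
Reactants: 21 chlorocyclobutanone
Product: 22 silyl enol ether (3R,4S)-3-ArB-8-(ArD-methyl)-7-(trimethylsilyloxy)-2-oxabicyclo[4.2.0]oct-7-en-4-yl benzoate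
Conditions: Zn dust, Me3SiCl, TMEDA, THF, 0 °C to rt
Reagents that add atoms: chlorotrimethylsilane, C[Si](C)(C)Cl
Why: Reductive silylation of an α-chloro ketone (zinc enolate trapped on oxygen) fixes the enol double bond at C5=C8, the only place the chloride allows; base-induced loss of HCl is avoided because 2-alkyl-2-chlorocyclobutanones eliminate toward the exocyclic carbon and deprotonation at C4a would expel O1 and open ring C.

Step 14
Reactants: 22 silyl enol ether
Product: 23 cyclobutenone (3R,4S)-3-ArB-8-(ArD-methyl)-7-oxo-2-oxabicyclo[4.2.0]oct-1(8)-en-4-yl benzoate (either epimer at C6, which is C4a)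
Conditions: Pd(OAc)2 (1.05 equiv), MeCN, rt
Reagents that add atoms: none
Why: Saegusa–Ito oxidation, in which divalent palladium binds C8 from the convex face, syn to the hydridic C8a–H, so that β-hydride elimination gives the push–pull 3-alkoxy enone, whereas the exocyclic alternative would force the di-ortho-substituted ring D into the plane of a benzylidene ketone.

Step 15
Reactants: 24 acetylene
Product: 27 (triisopropylsilyloxy)acetylene, via lithium acetylide 25 (not isolated), via lithium ethynolate 26 (not isolated)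
Conditions: acetylene (excess), n-BuLi, THF, −78 °C; premixed t-BuOOH and LiN(SiMe3)2, −78 to −10 °C; iPr3SiOTf, −78 °C to rt
Reagents that add atoms: tert-butyl hydroperoxide, CC(C)(C)OO; triisopropylsilyl trifluoromethanesulfonate, CC(C)[Si](C(C)C)(C(C)C)OS(=O)(=O)C(F)(F)F
Why: Oxidation of a lithium acetylide with lithium tert-butyl peroxide is the general route to ynolates, excess acetylene holds the monolithio species, and the bulky, oxophilic silyl triflate should silylate oxygen and not carbon.

Step 16
Reactants: 23 cyclobutenone; 27 (triisopropylsilyloxy)acetylene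
Product: 28 (2R,3S)-2-ArB-8-(ArD-methyl)-5-hydroxy-7-(triisopropylsilyloxy)chroman-3-yl benzoate
Conditions: 27 (2.5 equiv), toluene (0.1 M), 110 °C, sealed tube, argon
Reagents that add atoms: none
Why: Heating opens 23 by four-electron conrotation at C5–C4a; because C4a and C8a stay tied in ring C the C4 methylene can only turn outward, which gives the vinylketene O=C5=C8(CH2ArD)–C8a(O1)=C4a and denies it a 1,5-hydrogen shift. The nucleophilic CH terminus of 27 adds to the ketene carbon C5 and its oxygen-bearing carbon closes onto C8 in a [2+2] union, the 4-alkenylcyclobutenone so formed reopens, and ring A closes by six-electron disrotatory electrocyclisation that remakes C5–C4a, followed by tautomerisation to the C5 phenol. This is the Danheiser benzannulation of a cyclobutenone with a silyl ynol ether; thermal opening of 3-oxygenated cyclobutenones to vinylketenes is established, and only the fusion to a dihydropyran is untried. No stereocentre is created, C4a is erased, and C2 and C3 are bystanders. The step needs one orientation of the alkyne, and the polarisation of the ynol ether secures it, so O7 ends next to C8 and H6 next to C5, while the bridge sits on C8 because it was already on the alkene carbon of 23. The C3 benzoate, chosen in place of an ether, inductively holds back ionisation of the benzylic C2–O1 bond of the vinylogous ester at 110 °C.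

Step 17
Reactants: 28 (2R,3S)-2-ArB-8-(ArD-methyl)-5-hydroxy-7-(triisopropylsilyloxy)chroman-3-yl benzoate
Product: 30 (2R,3S)-2-ArB-8-(ArD-methyl)chroman-3,5,7-triol, via diphenol benzoate 29 (not isolated)
Conditions: Bu4NF, THF, 0 °C; then K2CO3, MeOH, rt, argon
Reagents that add atoms: none
Why: Fluoride desilylation of the aryl silyl ether followed by carbonate-mediated transesterification of the C3 benzoate, safe for C2 because ring B is still benzylated and no quinone methide can form.

Step 18
Reactants: 30 (2R,3S)-2-ArB-8-(ArD-methyl)chroman-3,5,7-triol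
Product: 31 pilosanol B
Conditions: H2 (1 atm), Pd(OH)2/C, THF–MeOH, rt
Reagents that add atoms: none
Why: Hydrogenolysis of the four aryl benzyl ethers, under which the chelated aryl ketone, the diarylmethane bridge and the C2–O1 bond persist as they do in the deprotection of benzylated catechins.

Compound list
1 | acrolein | C=CC=O | starting material
2 | benzoic anhydride | O=C(OC(=O)c1ccccc1)c1ccccc1 | starting material
3 | prop-2-ene-1,1-diyl dibenzoate | C=CC(OC(=O)c1ccccc1)OC(=O)c1ccccc1 | intermediate
4 | 3,4-bis(benzyloxy)benzaldehyde | O=Cc1ccc(OCc2ccccc2)c(OCc2ccccc2)c1 | starting material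
5 | (1R,2S)-1-[3,4-bis(benzyloxy)phenyl]-1-hydroxybut-3-en-2-yl benzoate | O[C@H](c1ccc(OCc2ccccc2)c(OCc2ccccc2)c1)[C@@H](OC(=O)c1ccccc1)C=C | intermediate
6 | (1R,2S)-1-[3,4-bis(benzyloxy)phenyl]-1-hydroxy-5-oxopentan-2-yl benzoate | O[C@H](c1ccc(OCc2ccccc2)c(OCc2ccccc2)c1)[C@@H](OC(=O)c1ccccc1)CCC=O | intermediate
7 | (2R,3S)-2-[3,4-bis(benzyloxy)phenyl]-6-hydroxytetrahydropyran-3-yl benzoate (anomers) | O1[C@H](c2ccc(OCc3ccccc3)c(OCc3ccccc3)c2)[C@@H](OC(=O)c2ccccc2)CCC1O | intermediate
8 | (2R,3S)-2-[3,4-bis(benzyloxy)phenyl]-3,4-dihydro-2H-pyran-3-yl benzoate | O1[C@H](c2ccc(OCc3ccccc3)c(OCc3ccccc3)c2)[C@@H](OC(=O)c2ccccc2)CC=C1 | intermediate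
9 | 2-methylphloroglucinol | Cc1c(O)cc(O)cc1O | starting material
10 | isobutyryl chloride | CC(C)C(=O)Cl | starting material
11 | 2-methyl-1-(2,4,6-trihydroxy-3-methylphenyl)propan-1-one | CC(C)C(=O)c1c(O)cc(O)c(C)c1O | intermediate
12 | 1-[4,6-bis(benzyloxy)-2-hydroxy-3-methylphenyl]-2-methylpropan-1-one | CC(C)C(=O)c1c(OCc2ccccc2)cc(OCc2ccccc2)c(C)c1O | intermediate
13 | 1-[4,6-bis(benzyloxy)-2-methoxy-3-methylphenyl]-2-methylpropan-1-one | CC(C)C(=O)c1c(OCc2ccccc2)cc(OCc2ccccc2)c(C)c1OC | intermediate
14 | 1-[4,6-bis(benzyloxy)-5-iodo-2-methoxy-3-methylphenyl]-2-methylpropan-1-one | CC(C)C(=O)c1c(OCc2ccccc2)c(I)c(OCc2ccccc2)c(C)c1OC | intermediate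
15 | (3-ethoxy-3-oxopropyl)zinc bromide | CCOC(=O)CC[Zn]Br | starting material
16 | ethyl 3-[2,6-bis(benzyloxy)-4-methoxy-3-methyl-5-(2-methylpropanoyl)phenyl]propanoate | CCOC(=O)CCc1c(OCc2ccccc2)c(C)c(OC)c(C(=O)C(C)C)c1OCc1ccccc1 | intermediate
17 | ethyl 2-chloro-3-ArD-propanoate (racemic) | CCOC(=O)C(Cl)Cc1c(OCc2ccccc2)c(C)c(OC)c(C(=O)C(C)C)c1OCc1ccccc1 | intermediate
18 | 2-chloro-3-ArD-propanoic acid (racemic) | OC(=O)C(Cl)Cc1c(OCc2ccccc2)c(C)c(OC)c(C(=O)C(C)C)c1OCc1ccccc1 | intermediate
19 | 2-chloro-3-ArD-propanoyl chloride | ClC(=O)C(Cl)Cc1c(OCc2ccccc2)c(C)c(OC)c(C(=O)C(C)C)c1OCc1ccccc1 | intermediate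
20 | (ArD-methyl)(chloro)ketene | O=C=C(Cl)Cc1c(OCc2ccccc2)c(C)c(OC)c(C(=O)C(C)C)c1OCc1ccccc1 | intermediate
21 | (3R,4S)-3-ArB-8-chloro-8-(ArD-methyl)-7-oxo-2-oxabicyclo[4.2.0]octan-4-yl benzoate (epimers at C1, C6, C8) | O=C1C(Cl)(Cc3c(OCc4ccccc4)c(C)c(OC)c(C(=O)C(C)C)c3OCc3ccccc3)C2O[C@H](c3ccc(OCc4ccccc4)c(OCc4ccccc4)c3)[C@@H](OC(=O)c3ccccc3)CC12 | intermediate
22 | (3R,4S)-3-ArB-8-(ArD-methyl)-7-(trimethylsilyloxy)-2-oxabicyclo[4.2.0]oct-7-en-4-yl benzoate | C[Si](C)(C)OC1=C(Cc3c(OCc4ccccc4)c(C)c(OC)c(C(=O)C(C)C)c3OCc3ccccc3)C2O[C@H](c3ccc(OCc4ccccc4)c(OCc4ccccc4)c3)[C@@H](OC(=O)c3ccccc3)CC12 | intermediate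
23 | (3R,4S)-3-ArB-8-(ArD-methyl)-7-oxo-2-oxabicyclo[4.2.0]oct-1(8)-en-4-yl benzoate (either epimer at C6) | O=C1C(Cc3c(OCc4ccccc4)c(C)c(OC)c(C(=O)C(C)C)c3OCc3ccccc3)=C2O[C@H](c3ccc(OCc4ccccc4)c(OCc4ccccc4)c3)[C@@H](OC(=O)c3ccccc3)CC12 | intermediate
24 | acetylene | C#C | starting material
25 | lithium acetylide | [Li+].[C-]#C | intermediate
26 | lithium ethynolate | [Li+].[O-]C#C | intermediate
27 | (triisopropylsilyloxy)acetylene | C#CO[Si](C(C)C)(C(C)C)C(C)C | intermediate
28 | (2R,3S)-2-ArB-8-(ArD-methyl)-5-hydroxy-7-(triisopropylsilyloxy)chroman-3-yl benzoate | COc1c(C)c(OCc2ccccc2)c(Cc2c(O[Si](C(C)C)(C(C)C)C(C)C)cc(O)c3c2O[C@H](c2ccc(OCc4ccccc4)c(OCc4ccccc4)c2)[C@@H](OC(=O)c2ccccc2)C3)c(OCc2ccccc2)c1C(=O)C(C)C | intermediate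
29 | (2R,3S)-2-ArB-8-(ArD-methyl)-5,7-dihydroxychroman-3-yl benzoate | COc1c(C)c(OCc2ccccc2)c(Cc2c(O)cc(O)c3c2O[C@H](c2ccc(OCc4ccccc4)c(OCc4ccccc4)c2)[C@@H](OC(=O)c2ccccc2)C3)c(OCc2ccccc2)c1C(=O)C(C)C | intermediate
30 | (2R,3S)-2-ArB-8-(ArD-methyl)chroman-3,5,7-triol | COc1c(C)c(OCc2ccccc2)c(Cc2c(O)cc(O)c3c2O[C@H](c2ccc(OCc4ccccc4)c(OCc4ccccc4)c2)[C@@H](O)C3)c(OCc2ccccc2)c1C(=O)C(C)C | intermediate
31 | pilosanol B | COc1c(C)c(O)c(Cc2c(O)cc(O)c3c2O[C@H](c2ccc(O)c(O)c2)[C@@H](O)C3)c(O)c1C(=O)C(C)C | target

Total step count: 18. Longest linear sequence: 13 steps (steps 5–14 and 16–18). The ring C branch (steps 1–4) and the ynol ether (step 15) run in parallel.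

Steps most likely to fail

Step 16. The vinylogous-ester stabilisation of 23 may push ring opening to temperatures at which the terminal ynol ether decays by oxygen-to-carbon silyl migration. The freshly formed phenol may also be acylated by the vinylketene. The fallback gives up the annulation and joins ring D to a ready-made ring A; it sets out from iodide 14 and returns at 31.
- Iodine–magnesium exchange of 14 (i-PrMgCl·LiCl, THF, −20 °C) and quenching with DMF should give ring D aldehyde F1.
- Purchased (+)-catechin is perbenzylated (BnBr, K2CO3, DMF; then NaH, BnBr) to penta-O-benzylcatechin F2.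
- NBS in CH2Cl2 at low temperature brominates F2 at C8, the known preferred site, to give 8-bromide F3.
- Bromine–lithium exchange (n-BuLi, THF, −78 °C) and addition to F1 should give diarylmethanol F4.
- Hydrogenolysis over Pd(OH)2/C removes the doubly benzylic hydroxyl together with the seven benzyl groups and reaches 31.

Step 14. β-Hydride loss may run toward the benzylic CH2, or β-alkoxide loss from the palladium enolate may open ring C. The fallback moves the leaving group onto C8a, so that the alkene is closed by β-elimination from a regiodefined C8 enolate. It sets out from lactol 7 (and acid 18 as ketene source) and returns at 23.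
- Oxidation of 7 (TEMPO, PhI(OAc)2) should give δ-lactone F5.
- Lawesson's reagent in warm toluene should give thionolactone F6.
- S-Methylation with MeOTf followed by i-Pr2NEt should give ketene O,S-acetal F7.
- Cycloaddition of F7 with chloroketene 20, generated as in step 12, should give 1-(methylthio)chlorocyclobutanone F8.
- Zinc dust in THF converts the C8–Cl bond of F8 into the zinc enolate, which expels methanethiolate, the better of the two leaving groups on C8a, to give 23.

Step 15. Silylation of the unhindered parent ynolate may occur at carbon, and monolithium acetylide may disproportionate during the oxidation. The fallback replaces the silyl ynol ether by an alkyl ynol ether made by the dichlorovinyl ether route; it sets out from 23 and returns at 30.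
- 2-(Trimethylsilyl)ethanol with KH and trichloroethylene should give 1,2-dichlorovinyl ether F9.
- n-BuLi (2.2 equiv, −78 °C) followed by methanol should give 2-(trimethylsilyl)ethyl ethynyl ether F10.
- Benzannulation of 23 with excess F10 in toluene at 100 °C should give 7-O-[2-(trimethylsilyl)ethyl] flavan F11.
- Bu4NF in DMF at 60 °C followed by K2CO3 in MeOH removes the silylethyl group and the benzoate to give 30.

Further compounds
F1 | step 16 | 2,6-bis(benzyloxy)-4-methoxy-3-methyl-5-(2-methylpropanoyl)benzaldehyde | O=Cc1c(OCc2ccccc2)c(C)c(OC)c(C(=O)C(C)C)c1OCc1ccccc1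
F2 | step 16 | (2R,3S)-3,5,7,3',4'-penta-O-benzylcatechin | c1c(OCc2ccccc2)cc(OCc2ccccc2)c2c1O[C@H](c1ccc(OCc3ccccc3)c(OCc3ccccc3)c1)[C@@H](OCc1ccccc1)C2
F3 | step 16 | (2R,3S)-8-bromo-3,5,7,3',4'-penta-O-benzylcatechin | Brc1c(OCc2ccccc2)cc(OCc2ccccc2)c2c1O[C@H](c1ccc(OCc3ccccc3)c(OCc3ccccc3)c1)[C@@H](OCc1ccccc1)C2
F4 | step 16 | ArD(hydroxy)methyl adduct at C8 of penta-O-benzylcatechin (carbinol epimers) | COc1c(C)c(OCc2ccccc2)c(C(O)c2c(OCc4ccccc4)cc(OCc4ccccc4)c3c2O[C@H](c2ccc(OCc4ccccc4)c(OCc4ccccc4)c2)[C@@H](OCc2ccccc2)C3)c(OCc2ccccc2)c1C(=O)C(C)C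
F5 | step 14 | (2R,3S)-2-ArB-6-oxotetrahydropyran-3-yl benzoate | O1[C@H](c2ccc(OCc3ccccc3)c(OCc3ccccc3)c2)[C@@H](OC(=O)c2ccccc2)CCC1=O
F6 | step 14 | (2R,3S)-2-ArB-6-thioxotetrahydropyran-3-yl benzoate | O1[C@H](c2ccc(OCc3ccccc3)c(OCc3ccccc3)c2)[C@@H](OC(=O)c2ccccc2)CCC1=S
F7 | step 14 | (2R,3S)-2-ArB-6-(methylthio)-3,4-dihydro-2H-pyran-3-yl benzoate | O1[C@H](c2ccc(OCc3ccccc3)c(OCc3ccccc3)c2)[C@@H](OC(=O)c2ccccc2)CC=C1SC
F8 | step 14 | (3R,4S)-3-ArB-8-chloro-8-(ArD-methyl)-1-(methylthio)-7-oxo-2-oxabicyclo[4.2.0]octan-4-yl benzoate | O=C1C(Cl)(Cc3c(OCc4ccccc4)c(C)c(OC)c(C(=O)C(C)C)c3OCc3ccccc3)C2(SC)O[C@H](c3ccc(OCc4ccccc4)c(OCc4ccccc4)c3)[C@@H](OC(=O)c3ccccc3)CC12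
F9 | step 15 | 1,2-dichlorovinyl 2-(trimethylsilyl)ethyl ether | ClC=C(Cl)OCC[Si](C)(C)C
F10 | step 15 | ethynyl 2-(trimethylsilyl)ethyl ether | C#COCC[Si](C)(C)C
F11 | step 15 | (2R,3S)-2-ArB-8-(ArD-methyl)-5-hydroxy-7-[2-(trimethylsilyl)ethoxy]chroman-3-yl benzoate | COc1c(C)c(OCc2ccccc2)c(Cc2c(OCC[Si](C)(C)C)cc(O)c3c2O[C@H](c2ccc(OCc4ccccc4)c(OCc4ccccc4)c2)[C@@H](OC(=O)c2ccccc2)C3)c(OCc2ccccc2)c1C(=O)C(C)C
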